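The numbers of this flask are assumed; the result is computed.

In the early hours of this fed flask the initiator sits charged while free monomer trickles in, so the first question is how long chains go on being begun.

    free monomer + initiator → living end + monomer in chains (k1 = 0.18 L mol⁻¹ min⁻¹)
    initiator → spent initiator (k2 = 1.3 × 10⁻⁶ min⁻¹)
    free monomer + living end → monomer in chains + living end, rate k3*[living end]*[free monomer] (k3 = 0.046 L mol⁻¹ min⁻¹)

- elm: free monomer 0.10 M (fed, over 2.5 d); initiator 2.5 mol%; time 2.5 d; the fed solution adds 0.25 times the starting volume
- alder: free monomer 0.10 M (fed, over 2.5 d); initiator 2.5 mol%; time 5.0 d; the fed solution adds 0.25 times the starting volume

- charges are per starting volume, the dose included; the dosed solution carries all of it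
- the average divides the monomer in chains by the number of chains begun, living and dead together
- run time (elm): 2.5 d

1. which of the two ends with the longer chains by the average number of monomer units in a chain (chains begun, living or dead) ("neither" if they lie within 10%) (elm / alder / neither)
2. average number of monomer units in a chain (chains begun, living or dead) at the end, elm
3. average number of monomer units in a chain (chains begun, living or dead) at the end, alder

How long does the initiator last? [free monomer] climbs at about 0.0400 M d⁻¹, and against that rising concentration my reckoning, with dilution ignored, gives the initiator a lifetime of about 0.439 d, which is shorter than the dosing time of 2.5 d.

Does the side step to spent initiator take a real share? It takes hardly any, about 0.0822% over that lifetime, so the chains begun number 0.00250 M per starting volume.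

What, then, can be frozen? [living end] can, since propagation returns the living end it uses and the scheme has no step that ends one. After the feed [living end] stays at 0.00200 M, and free monomer decays in a pseudo-first-order way. Its time constant, the living-end clock, is one over k3 times the frozen [living end], 7.55 d.

But during the feed [living end] is not frozen, is it? No, it grows from nothing as the initiator reacts and is thinned by dilution as the feed goes on, so this is rough. The dosing time is shorter than the clock, so I let fed free monomer sit on average half of the dosing time, and 16.6% of it reacts. Dividing by the loading gives elm 6.62 units per chain.

And alder? Alder is elm plus 2.50 d at fixed volume, in which the clock leaves 71.8% of the free monomer, so I commit to 16.0 units per chain, far longer than elm's.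

The forecast also names alder, with 6.9 for elm and 16.2 for alder, both higher than my figures, holding that “the initiator is essentially all converted early”.

Elm ends at 6.88 and alder at 16.2 units per chain, so alder has the longer chains, as forecast, and alder's average has moved by 1.62 at 1.6 mol% or 3.6 mol% of initiator, with the other amounts and the time held. Alder holds 82.8% of the free monomer charged at the end of the feed, and the clock of 7.55 d takes that to 59.5% at 5.00 d, where the flask stands at 59.5%. Elm read at 10 d goes by the same clock to 30.7%, or 27.7 units per chain, and its reading is 31% and 27.7.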